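## Analysis of the target

The target 16 is the methyl ester of a linear tridepside: three orsellinate rings joined head to tail by two aryl ester bonds. Each ring is a benzene with the carbonyl carbon on C1, oxygens on C2 and C4 and a methyl group on C6. Ring A is the terminal acyl ring with free hydroxyls on C2 and C4; ring B is the central ring, acylated on O4 by ring A and free at O2; ring C carries the methyl ester, is acylated on O4 by ring B and is free at O2. There is no stereocentre and no ring to close, so the task is to set the substitution pattern and to tell six phenolic oxygens on three nearly identical rings apart. The two depside bonds are aryl esters that hydroxide, alkoxide and amine nucleophiles cleave or scramble, and the free phenols are oxidisable, so the late steps must be neutral and mild. Every ester carbonyl is flanked by two ortho substituents, so each ester-forming step is hindered. The strategy rests on ring A: the methyl carbon on C6 and the carbonyl carbon on C1 are neighbours, and C1 is followed by the oxygen-bearing C2, with the second oxygen on C4. This is the pattern left when a carbon nucleophile and a carbon electrophile add across the triple bond of a 3,5-dioxygenated benzyne. Ring B shows the same pattern, so the acid made this way can serve both rings.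

## Retrosynthetic reasoning

**16 from 15.** The last operation removes the two benzyl ethers on O2 and O4 of ring A in 15. Benzyl is chosen because it leaves under neutral catalytic hydrogenolysis, which touches neither the two aryl esters nor the methyl ester.

**15 from 11 and 14.** The ester bond between the C1 carbonyl of ring A and O4 of ring B is cut. This gives acid chloride 11 and the didepside triol 14. In 14 only O4 of ring B is free of a hydrogen bond; O2 of ring B and O2 of ring C are each chelated to an ortho ester carbonyl. The forward acylation therefore has to distinguish one unhindered, more acidic phenol from two chelated, hindered ones.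

**14 from 13, and 13 from 11 and 12.** The ester bond between ring B and O4 of ring C is cut in the same way. Ring B is again acid chloride 11 and ring C is methyl orsellinate 12, used without protection because its O4 hydroxyl is the only unchelated one. Removal of the benzyl groups from 13 frees O4 of ring B for the second acylation. One acyl donor thus supplies two of the three rings, and no further protecting group is needed.

**11 from 10.** The acid chloride is the activated form of 2,4-bis(benzyloxy)-6-methylbenzoic acid 10.

**10 from 3, 4 and 5 (key disconnection).** The C6–CH3 bond and the C1–CO2H bond of 10 are both cut. This leads back to aryne 7, methylmagnesium bromide 4 and carbon dioxide 5. The cut is made here because these two bonds lie on the two carbons of one aryne triple bond, and the benzyloxy group next to that triple bond decides which carbon takes the nucleophile. Aryne 7 is generated from iodo sulfonate 3 by halogen–magnesium exchange and loss of the sulfonate. Forward, the methyl group must add to the aryne carbon remote from the flanking benzyloxy group, so that the arylmagnesium 8 has its metal beside that oxygen, where 5 captures it. What is gained is the full orsellinate pattern in one operation on a simple trioxygenated benzene.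

**3 from 2, and 2 from 1.** The sulfonate is installed on the hydroxyl of iodophenol 2, and the iodine is introduced ortho to the hydroxyl of 3,5-bis(benzyloxy)phenol 1. The two ortho positions of 1 are equivalent, so only ortho against para selectivity has to be secured.

## Alternatives that were turned down

**Alternative 1: [3+3] cycloaromatisation (Chan type) that builds ring B.**
- Disconnection: ring B is cut at C3–C4 and C1–C6 into a four-carbon 1,3-dioxygenated unit that already carries the ester to ring C, and a three-carbon β-methoxy enoyl unit.
- Forward key step: the bis-silyl dienol ether A2 reacts with (E)-3-methoxybut-2-enoyl chloride A3 under a strong Lewis acid. Its terminal carbon is acylated, its central carbon then replaces the methoxy group at the β-carbon, and aromatisation gives didepside A1.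
- For: the ester to ring C is made at an unhindered acetoacetate stage, not by hindered aroylation. Ring B arises with O4 free, so no hydrogenolysis is needed between the two acylations. On these two points it is stronger than the chosen route.
- Against: the orientation of the union is not secured. If the terminal carbon adds in conjugate fashion first and the central carbon is acylated, the methyl group ends up para to the ester carbon, as in isomer A4. Enolising an aryl acetoacetate invites loss of the aryloxide, and the Lewis acid threatens the benzyl ether and the aryl ester. Ring A must still be made and attached, so an acid such as 10 is needed anyway.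
- Comparison: A1 is the counterpart of 14 with one extra benzyl group. Reaching it needs O2-selective protection of 12, acetoacetylation, double silylation and the annulation, which is not shorter than steps 1 to 6 here. In its place the chosen strategy offers a pattern fixed by aryne polarisation and one acid used for two rings.

**Alternative 2: pyrone to arene, ring A by inverse-demand Diels–Alder reaction.**
- Disconnection: ring A is cut at C3–C4 and C5–C6. C1, C2, C3 and C6 with their ester, benzyloxy and methyl groups come from a 2-pyrone; C4 and C5 come from a ketene acetal.
- Forward key step: pyrone ester A6 adds 1,1-bis(trimethylsilyloxy)ethene A7 across the two pyrone termini. The bridged adduct undergoes decarboxylative cycloreversion and loses silanol to give tribenzyl ether A5.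
- For: the polarisation of the pyrone fixes the regiochemistry as firmly as the aryne addition does. O4 of ring A arises free while O2 is benzylated, a differentiation the chosen route does not provide, although this target does not need it.
- Against: the 4-benzyloxy group donates into the pyrone and the methyl-bearing terminus is fully substituted, so the diene is a poor partner for an electron-rich dienophile and heat is needed on a molecule with three esters. A7 is hydrolytically labile. The pyrone acid and a fully protected didepside phenol each need their own synthesis.
- Comparison: the route is clearly longer, and the arene-forming step falls at the end on the most advanced material. The chosen strategy places it at the start on a small molecule.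

**Alternative 3: vinylketene benzannulation of an ynol ester (Danheiser benzannulation) that makes ring C.**
- Disconnection: ring C is cut into a four-carbon unit (C1, C6, C5 and the C2 carbon) and a two-carbon alkyne unit (C3 and C4) that carries the depside oxygen.
- Forward key step: light converts diazo enone A9 by Wolff rearrangement into a ketene (C5–C6 bond). This adds ethynyl ester A10 in a [2+2] sense (C2–C3 and C4–C5 bonds). Four-electron ring opening and six-electron ring closure (C1–C2 bond) give phenol A8.
- For: it is the most convergent plan. The O2 hydroxyl of ring C arises free and O4 is acylated by construction, so no site-selective acylation is needed. On this point it is stronger than the chosen route.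
- Against: the benzannulation needs an electron-rich alkyne. An acyloxyalkyne is far less nucleophilic than an alkoxy- or siloxyalkyne and is itself an activated ester. The ketene from A9 carries a conjugated ester and is electron-poor. Making A10 from a hindered didepside acid is uncertain in its own right. The ring that is built is that of 12, which can be bought.
- Comparison: the most uncertain step is spent on the most elaborate fragment. The chosen strategy spends it on a compound three steps from a purchased phenol and relies afterwards on the well-founded difference between a chelated and a free phenol.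

Key step: step 3

Assumption: compounds 1, 4, 5 and 12 are bought, and acid 10 is prepared on a scale that covers both acylations (steps 5 and 7).

## Route

**Step 1**
Reactants: 1 3,5-bis(benzyloxy)phenol
Product: 2 3,5-bis(benzyloxy)-2-iodophenol
Conditions: NIS (1.0 equiv), CH2Cl2, −78 → 0 °C, dark
Reagents that add atoms: N-iodosuccinimide, O=C1CCC(=O)N1I
Why: Electrophilic aromatic iodination; the two equivalent positions ortho to the free hydroxyl should react in preference to C4, which is shielded by two flanking benzyloxy groups, and hydrogen bonding of the imide to the phenol in a non-polar solvent delivers iodine to the ortho position; one equivalent at low temperature limits di-iodination.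

**Step 2**
Reactants: 2 3,5-bis(benzyloxy)-2-iodophenol
Product: 3 3,5-bis(benzyloxy)-2-iodophenyl 4-chlorobenzenesulfonate
Conditions: 4-ClC6H4SO2Cl (1.1 equiv), Et3N, DMAP (cat.), CH2Cl2, 0 °C → rt
Reagents that add atoms: 4-chlorobenzenesulfonyl chloride, O=S(=O)(Cl)c1ccc(Cl)cc1
Why: O-Sulfonylation of a phenol under amine base with nucleophilic catalysis; the single ortho iodine slows but does not block attack of the phenoxide at sulfur, and the benzyl ethers and the aryl iodide are inert.

**Step 3**
Reactants: 3 3,5-bis(benzyloxy)-2-iodophenyl 4-chlorobenzenesulfonate; 4 methylmagnesium bromide; 5 carbon dioxide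
Product: 10 2,4-bis(benzyloxy)-6-methylbenzoic acid, via magnesiated sulfonate 6 (not isolated), via aryne 7 (not isolated), via arylmagnesium bromide 8 (not isolated), via magnesium carboxylate 9 (not isolated)
Conditions: i-PrMgCl·LiCl (1.0 equiv), THF, −78 °C; MeMgBr (3 equiv), −78 °C → rt; CO2 (gas), −20 °C → rt; aq. HCl
Reagents that add atoms: none
Why: Iodine–magnesium exchange at the carbon between the sulfonate and a benzyloxy group gives arylmagnesium 6, which on warming expels the neighbouring 4-chlorobenzenesulfonate to give aryne 7, whose triple bond joins the former C–I carbon (next to a benzyloxy group) and the former C–O carbon (next to a hydrogen). Methylmagnesium bromide 4, present in excess, adds its methyl group to the aryne carbon remote from the flanking benzyloxy group, so that magnesium sits beside that oxygen in 8, and carboxylation by 5 followed by acidification of 9 gives 10 with methyl and carboxyl on adjacent carbons and the carboxyl next to oxygen. The closest known reaction type is the three-component coupling of a 3-alkoxybenzyne with a Grignard reagent and an electrophile, combined with aryne generation from a 2-iodoaryl sulfonate by halogen–magnesium exchange. No ring is closed and no stereocentre is formed. The selectivity needed is regiochemical: the inductively withdrawing benzyloxy group distorts the aryne so that the distal carbon is the more electrophilic, and the developing carbanion is stabilised ortho to that oxygen and chelated by it, while the second benzyloxy group, para to the anionic carbon, has only a minor influence. Chemoselectivity rests on the order of addition, since the exchange should be complete at −78 °C before 4 is added, which avoids attack of 4 at sulfur, and the excess of 4 should outcompete the hindered arylmagnesium species 6 and 8 for the aryne. Benzyl ethers tolerate Grignard reagents at these temperatures, which is why magnesium and not lithium chemistry is used.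

**Step 4**
Reactants: 10 2,4-bis(benzyloxy)-6-methylbenzoic acid
Product: 11 2,4-bis(benzyloxy)-6-methylbenzoyl chloride
Conditions: (COCl)2, DMF (cat.), CH2Cl2, 0 °C → rt; concentrate, use crude
Reagents that add atoms: oxalyl chloride, O=C(Cl)C(=O)Cl
Why: Acid chloride formation through the chloroiminium salt from DMF and oxalyl chloride; the conditions are mild enough for aryl benzyl ethers, and di-ortho-substituted alkoxybenzoyl chlorides are stable enough to be used directly.

**Step 5**
Reactants: 11 2,4-bis(benzyloxy)-6-methylbenzoyl chloride; 12 methyl orsellinate
Product: 13 methyl 4-{[2,4-bis(benzyloxy)-6-methylbenzoyl]oxy}-2-hydroxy-6-methylbenzoate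
Conditions: Et3N (1.2 equiv), DMAP (cat.), CH2Cl2, 0 °C → rt
Reagents that add atoms: none
Why: Esterification of a phenol by an acid chloride with nucleophilic catalysis; O4 of 12 is the more acidic, unhindered hydroxyl, whereas O2 is held in a hydrogen bond to the ester carbonyl and flanked by it, so the hindered acyl donor should react at O4 only.

**Step 6**
Reactants: 13 methyl 4-{[2,4-bis(benzyloxy)-6-methylbenzoyl]oxy}-2-hydroxy-6-methylbenzoate
Product: 14 methyl 4-[(2,4-dihydroxy-6-methylbenzoyl)oxy]-2-hydroxy-6-methylbenzoate
Conditions: H2 (1 atm), Pd/C, EtOAc/THF, rt
Reagents that add atoms: none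
Why: Catalytic hydrogenolysis of benzyl aryl ethers; the aryl ester, the methyl ester and the arenes are inert under one atmosphere of hydrogen at room temperature in a neutral, non-nucleophilic solvent.

**Step 7**
Reactants: 11 2,4-bis(benzyloxy)-6-methylbenzoyl chloride; 14 methyl 4-[(2,4-dihydroxy-6-methylbenzoyl)oxy]-2-hydroxy-6-methylbenzoate
Product: 15 methyl 4-{[4-{[2,4-bis(benzyloxy)-6-methylbenzoyl]oxy}-2-hydroxy-6-methylbenzoyl]oxy}-2-hydroxy-6-methylbenzoate
Conditions: 11 (1.0 equiv), Et3N (1.1 equiv), DMAP (cat.), CH2Cl2/THF, −20 → 0 °C
Reagents that add atoms: none
Why: The same acid chloride esterification; of the three hydroxyls only O4 of ring B is free of a hydrogen bond and para to a carbonyl, hence the most acidic and least hindered, while O2 of ring B and O2 of ring C are chelated to ortho ester carbonyls and are poor nucleophiles toward a di-ortho-substituted benzoyl chloride; one equivalent of 11 at low temperature should keep the reaction at mono-acylation.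

**Step 8**
Reactants: 15 methyl 4-{[4-{[2,4-bis(benzyloxy)-6-methylbenzoyl]oxy}-2-hydroxy-6-methylbenzoyl]oxy}-2-hydroxy-6-methylbenzoate
Product: 16 methyl 4-({4-[(2,4-dihydroxy-6-methylbenzoyl)oxy]-2-hydroxy-6-methylbenzoyl}oxy)-2-hydroxy-6-methylbenzoate (target)
Conditions: H2 (1 atm), Pd/C, EtOAc/THF, rt
Reagents that add atoms: none
Why: Catalytic hydrogenolysis of the two remaining benzyl ethers under neutral conditions, which should leave both depside bonds and the methyl ester untouched and give the target directly.

## Compound list

1 | 3,5-bis(benzyloxy)phenol | Oc1cc(OCc2ccccc2)cc(OCc2ccccc2)c1 | starting material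
2 | 3,5-bis(benzyloxy)-2-iodophenol | Oc1cc(OCc2ccccc2)cc(OCc2ccccc2)c1I | intermediate
3 | 3,5-bis(benzyloxy)-2-iodophenyl 4-chlorobenzenesulfonate | Clc1ccc(cc1)S(=O)(=O)Oc1cc(OCc2ccccc2)cc(OCc2ccccc2)c1I | intermediate
4 | methylmagnesium bromide | C[Mg]Br | starting material
5 | carbon dioxide | O=C=O | starting material
6 | [2,4-bis(benzyloxy)-6-{[(4-chlorophenyl)sulfonyl]oxy}phenyl]magnesium chloride (not isolated) | Cl[Mg]c1c(OS(=O)(=O)c2ccc(Cl)cc2)cc(OCc2ccccc2)cc1OCc1ccccc1 | intermediate
7 | 3,5-bis(benzyloxy)benzyne (3,5-bis(benzyloxy)-1,2-didehydrobenzene; not isolated) | C1#CC(OCc2ccccc2)=CC(OCc2ccccc2)=C1 | intermediate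
8 | [2,4-bis(benzyloxy)-6-methylphenyl]magnesium bromide (not isolated) | Cc1cc(OCc2ccccc2)cc(OCc2ccccc2)c1[Mg]Br | intermediate
9 | bromomagnesium 2,4-bis(benzyloxy)-6-methylbenzoate (not isolated) | Cc1cc(OCc2ccccc2)cc(OCc2ccccc2)c1C(=O)O[Mg]Br | intermediate
10 | 2,4-bis(benzyloxy)-6-methylbenzoic acid | Cc1cc(OCc2ccccc2)cc(OCc2ccccc2)c1C(=O)O | intermediate
11 | 2,4-bis(benzyloxy)-6-methylbenzoyl chloride | Cc1cc(OCc2ccccc2)cc(OCc2ccccc2)c1C(=O)Cl | intermediate
12 | methyl orsellinate (methyl 2,4-dihydroxy-6-methylbenzoate) | COC(=O)c1c(C)cc(O)cc1O | starting material
13 | methyl 4-{[2,4-bis(benzyloxy)-6-methylbenzoyl]oxy}-2-hydroxy-6-methylbenzoate | COC(=O)c1c(C)cc(OC(=O)c2c(C)cc(OCc3ccccc3)cc2OCc2ccccc2)cc1O | intermediate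
14 | methyl 4-[(2,4-dihydroxy-6-methylbenzoyl)oxy]-2-hydroxy-6-methylbenzoate | COC(=O)c1c(C)cc(OC(=O)c2c(C)cc(O)cc2O)cc1O | intermediate
15 | methyl 4-{[4-{[2,4-bis(benzyloxy)-6-methylbenzoyl]oxy}-2-hydroxy-6-methylbenzoyl]oxy}-2-hydroxy-6-methylbenzoate | COC(=O)c1c(C)cc(OC(=O)c2c(C)cc(OC(=O)c3c(C)cc(OCc4ccccc4)cc3OCc3ccccc3)cc2O)cc1O | intermediate
16 | methyl 4-({4-[(2,4-dihydroxy-6-methylbenzoyl)oxy]-2-hydroxy-6-methylbenzoyl}oxy)-2-hydroxy-6-methylbenzoate (CNP0212402.0) | COC(=O)c1c(C)cc(OC(=O)c2c(C)cc(OC(=O)c3c(C)cc(O)cc3O)cc2O)cc1O | target

## Step count and least certain steps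

Total step count: 8. Longest linear sequence: 8 steps (1 → 2 → 3 → 10 → 11 → 13 → 14 → 15 → 16); 12 enters at step 5 and 11 is used a second time in step 7.

**Step 3 (key step).**
- What may go wrong: capture of the aryne by the methyl Grignard reagent may be slow, because methylmagnesium halides are aggregated and only moderately nucleophilic. The aryne would then be consumed by the arylmagnesium species in the flask (biaryl formation) or by halide. Incomplete exchange would also leave 3 open to attack at sulfur.
- Fallback: it sets out from 12 and comes back at 10. Exhaustive O-benzylation of 12 (BnBr, K2CO3, DMF, 70 °C) should give methyl 2,4-bis(benzyloxy)-6-methylbenzoate F1. Hydrolysis of this hindered ester (KOH, DMSO/H2O, 90 °C) should give 10.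

**Step 1.**
- What may go wrong: regioselectivity may be poor. Substitution para to the hydroxyl, between the two benzyloxy groups, or a second iodination can compete, because all three free ring positions are strongly activated.
- Fallback: it sets out from 1 and comes back at 2. Protection of 1 (MOMCl, i-Pr2NEt, CH2Cl2) should give 1,3-bis(benzyloxy)-5-(methoxymethoxy)benzene F2. Directed ortho-lithiation, steered by chelation to the acetal to the position between the acetal and a benzyloxy group (n-BuLi, THF, 0 °C; then I2), should give 1,5-bis(benzyloxy)-2-iodo-3-(methoxymethoxy)benzene F3. Acetal cleavage (HCl, MeOH, rt) should give 2.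

**Step 7.**
- What may go wrong: site selectivity may be incomplete. A chelated hydroxyl of the triol may be acylated once the free one has reacted, or acyl groups may transfer between phenoxides under the basic conditions.
- Fallback: the tridepside is assembled from the acyl end, so that each coupling partner has only one unchelated hydroxyl. It sets out from 11 and comes back at 15; steps 5 and 6 are then not needed. Acylation of purchased 2,4-dihydroxy-6-methylbenzaldehyde F4 with 11 (Et3N, DMAP, CH2Cl2) should give 4-formyl-3-hydroxy-5-methylphenyl 2,4-bis(benzyloxy)-6-methylbenzoate F5. Pinnick oxidation (NaClO2, NaH2PO4, 2-methyl-2-butene, t-BuOH/H2O) should give 4-{[2,4-bis(benzyloxy)-6-methylbenzoyl]oxy}-2-hydroxy-6-methylbenzoic acid F6. Condensation of F6 with 12 by the mixed-anhydride method ((CF3CO)2O, toluene, rt) should give 15.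

**Step 4.**
- What may go wrong: the ortho benzyl group may be lost through participation of the ether oxygen at the acylium stage, or the electron-rich acid chloride may hydrolyse on handling.
- Fallback: the acid chloride is avoided. It sets out from 10 and comes back at 13. Treatment of 10 and 12 with (CF3CO)2O in toluene at rt should form 2,4-bis(benzyloxy)-6-methylbenzoic trifluoroacetic anhydride F7 in the flask, which acylates O4 of 12 to give 13. The same procedure with 14 would replace step 7.

## Further compounds

F1 | step 3 | methyl 2,4-bis(benzyloxy)-6-methylbenzoate | COC(=O)c1c(C)cc(OCc2ccccc2)cc1OCc1ccccc1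
F2 | step 1 | 1,3-bis(benzyloxy)-5-(methoxymethoxy)benzene | COCOc1cc(OCc2ccccc2)cc(OCc2ccccc2)c1
F3 | step 1 | 1,5-bis(benzyloxy)-2-iodo-3-(methoxymethoxy)benzene | COCOc1cc(OCc2ccccc2)cc(OCc2ccccc2)c1I
F4 | step 7 | 2,4-dihydroxy-6-methylbenzaldehyde (purchased) | Cc1cc(O)cc(O)c1C=O
F5 | step 7 | 4-formyl-3-hydroxy-5-methylphenyl 2,4-bis(benzyloxy)-6-methylbenzoate | O=Cc1c(C)cc(OC(=O)c2c(C)cc(OCc3ccccc3)cc2OCc2ccccc2)cc1O
F6 | step 7 | 4-{[2,4-bis(benzyloxy)-6-methylbenzoyl]oxy}-2-hydroxy-6-methylbenzoic acid | OC(=O)c1c(C)cc(OC(=O)c2c(C)cc(OCc3ccccc3)cc2OCc2ccccc2)cc1O
F7 | step 4 | 2,4-bis(benzyloxy)-6-methylbenzoic trifluoroacetic anhydride | Cc1cc(OCc2ccccc2)cc(OCc2ccccc2)c1C(=O)OC(=O)C(F)(F)F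
A1 | alternative 1 | methyl 2-(benzyloxy)-4-[(2,4-dihydroxy-6-methylbenzoyl)oxy]-6-methylbenzoate | COC(=O)c1c(C)cc(OC(=O)c2c(C)cc(O)cc2O)cc1OCc1ccccc1
A2 | alternative 1 | methyl 2-(benzyloxy)-4-{[1,3-bis(trimethylsilyloxy)buta-1,3-dien-1-yl]oxy}-6-methylbenzoate (ketene acetal geometry left open) | COC(=O)c1c(C)cc(OC(O[Si](C)(C)C)=CC(=C)O[Si](C)(C)C)cc1OCc1ccccc1
A3 | alternative 1 | (E)-3-methoxybut-2-enoyl chloride | CO/C(C)=C/C(=O)Cl
A4 | alternative 1 | methyl 2-(benzyloxy)-4-[(2,6-dihydroxy-4-methylbenzoyl)oxy]-6-methylbenzoate | COC(=O)c1c(C)cc(OC(=O)c2c(O)cc(C)cc2O)cc1OCc1ccccc1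
A5 | alternative 2 | methyl 2-(benzyloxy)-4-{[2-(benzyloxy)-4-{[2-(benzyloxy)-4-hydroxy-6-methylbenzoyl]oxy}-6-methylbenzoyl]oxy}-6-methylbenzoate | COC(=O)c1c(C)cc(OC(=O)c2c(C)cc(OC(=O)c3c(C)cc(O)cc3OCc3ccccc3)cc2OCc2ccccc2)cc1OCc1ccccc1
A6 | alternative 2 | methyl 2-(benzyloxy)-4-{[2-(benzyloxy)-4-{[4-(benzyloxy)-6-methyl-2-oxo-2H-pyran-5-carbonyl]oxy}-6-methylbenzoyl]oxy}-6-methylbenzoate | COC(=O)c1c(C)cc(OC(=O)c2c(C)cc(OC(=O)C3=C(C)OC(=O)C=C3OCc3ccccc3)cc2OCc2ccccc2)cc1OCc1ccccc1
A7 | alternative 2 | 1,1-bis(trimethylsilyloxy)ethene | C=C(O[Si](C)(C)C)O[Si](C)(C)C
A8 | alternative 3 | methyl 4-{[2-(benzyloxy)-4-{[2,4-bis(benzyloxy)-6-methylbenzoyl]oxy}-6-methylbenzoyl]oxy}-2-hydroxy-6-methylbenzoate | COC(=O)c1c(C)cc(OC(=O)c2c(C)cc(OC(=O)c3c(C)cc(OCc4ccccc4)cc3OCc3ccccc3)cc2OCc2ccccc2)cc1O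
A9 | alternative 3 | methyl (E)-5-diazo-3-methyl-4-oxopent-2-enoate | COC(=O)/C=C(\C)C(=O)C=[N+]=[N-]
A10 | alternative 3 | ethynyl 2-(benzyloxy)-4-{[2,4-bis(benzyloxy)-6-methylbenzoyl]oxy}-6-methylbenzoate | C#COC(=O)c1c(C)cc(OC(=O)c2c(C)cc(OCc3ccccc3)cc2OCc2ccccc2)cc1OCc1ccccc1
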